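**Assumptions:** (i) Myrcenol (2-methyl-6-methylideneoct-7-en-2-ol) is a commercial fragrance terpene alcohol. (ii) The bifunctional catalyst pseudo-enantiomer (quinine- or quinidine-derived) is chosen to deliver the (2S)-flavanone, and the configuration is confirmed against authentic (S)-eriodictyol-type CD and HPLC. (iii) The unhindered 6'-OH of chalcone 5 cyclizes in preference to the 2'-OH flanked by the chain; any 8-substituted regioisomer is separable.

## Retrosynthetic overview
- Target **6** is a 6-(7-hydroxygeranyl) (2S)-flavanone. The C ring is the only ring formed, last, by an enantioselective intramolecular oxa-Michael closure of chalcone **5** (O1–C2 bond).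
- Chalcone **5** comes from a Claisen–Schmidt condensation of the chain-bearing acetophenone **3** with protocatechualdehyde (**4**).
- Acetophenone **3** comes from a desymmetrizing Pd–H hydro-C-allylation of phloroacetophenone (**1**) with the 1,3-diene myrcenol (**2**). The two C–H sites (C3 and C5) of **1** are equivalent, so there is no regiochemical problem. The (E)-trisubstituted olefin and the tertiary alcohol chain are installed in one C–C bond-forming step with no protecting groups.
- Ring order: the A ring (from **1**) and B ring (from **4**) are already aromatic, and only the pyranone ring is built.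

## Route

**Step 1 (key step)**
Reactants: **1** 2,4,6-trihydroxyacetophenone (3 equiv); **2** myrcenol (1 equiv)
Product: **3** 1-[2,4,6-trihydroxy-3-((E)-7-hydroxy-3,7-dimethyloct-2-en-1-yl)phenyl]ethan-1-one
Conditions: Pd2(dba)3 (2.5 mol%), DPEphos (6 mol%), 1,4-dioxane, 60 °C, 16 h, N2; the excess **1** is recovered by chromatography.
Reagents that add atoms: none (**1** and **2** supply all atoms; the reaction is an atom-economic addition).
Why: Acidic phenol **1** protonates Pd(0) to give Pd(II)–H, which delivers H to the terminal =CH2 of the 1,1-disubstituted alkene of **2**. This gives a π-allyl-Pd in which the larger chain sits syn, so the C-nucleophilic C3 of **1** attacks the unhindered CH2 terminus and gives the (E)-trisubstituted alkene, with the tertiary alcohol untouched.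
Proposed new method: Pd-catalysed diene hydro-C-allylation of an acylphloroglucinol (Pd–H hydrofunctionalization of a 2-substituted 1,3-diene, as in Pd-catalysed hydroalkylation of dienes with 1,3-diketones and hydroamination of myrcene). The expected risks are O- versus C-attack and dialkylation, which the 3-fold excess of **1** suppresses. **1** has two equivalent reactive sites (C3 and C5), so only one constitutional mono-C-alkyl product is possible.

**Step 2**
Reactants: **3**; **4** 3,4-dihydroxybenzaldehyde (protocatechualdehyde)
Product: **5** (E)-3-(3,4-dihydroxyphenyl)-1-[2,4,6-trihydroxy-3-((E)-7-hydroxy-3,7-dimethyloct-2-en-1-yl)phenyl]prop-2-en-1-one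
Conditions: KOH (8 equiv), EtOH/H2O 1:1, N2, 25→45 °C, 24 h; then cooled to 0 °C and acidified to pH ~5 with AcOH/NaH2PO4 and extracted at once.
Reagents that add atoms: none (water is lost; KOH and AcOH leave only salts).
Why: Claisen–Schmidt aldol condensation through the acetophenone enolate gives the thermodynamic (E)-enone. Only mild base and weak acid are used, so the tertiary alcohol and the trisubstituted alkene survive. Degassing protects the catechol, and the 2',6'-dihydroxychalcone stays open at pH ~5 and 0 °C, as naringenin chalcone does, so no racemic flavanone forms.

**Step 3**
Reactants: **5**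
Product: **6** (2S)-5,7,3',4'-tetrahydroxy-6-((E)-7-hydroxy-3,7-dimethyloct-2-en-1-yl)flavanone (Prokinawan)
Conditions: quinine- or quinidine-derived bifunctional thiourea (10 mol%, the appropriate pseudo-enantiomer), THF/toluene 1:1 (0.02 M), 20 °C, 48 h, N2; purification on Sephadex LH-20 (neutral).
Reagents that add atoms: none (intramolecular isomerization).
Why: The bifunctional catalyst deprotonates the free 6'-OH with its tertiary amine and binds the enone carbonyl with its thiourea N–H groups, so the phenoxide adds to one enantioface of the β-carbon in a 6-endo intramolecular oxa-Michael addition. This sets C2 as (S), and nothing follows that could scramble it; the mild, neutral, low-temperature conditions avoid retro-Michael racemization of the 5-hydroxyflavanone.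
Proposed new method: The enantioselective oxa-Michael cyclization of a 2',6'-dihydroxychalcone carrying a free catechol and a 3'-alkyl group extends known bifunctional-organocatalytic cyclizations of 2'-hydroxychalcones, which mimic chalcone isomerase. The 6'-OH is unhindered, whereas the 2'-OH is flanked by the chain, which favors the 6-substituted rather than the 8-substituted flavanone.

## Compound list
1 | 2,4,6-trihydroxyacetophenone | CC(=O)c1c(O)cc(O)cc1O | starting material
2 | myrcenol (2-methyl-6-methylideneoct-7-en-2-ol) | CC(C)(O)CCCC(=C)C=C | starting material
3 | 3'-[(E)-7-hydroxy-3,7-dimethyloct-2-enyl]-2',4',6'-trihydroxyacetophenone | C/C(=C\Cc1c(O)cc(O)c(C(C)=O)c1O)CCCC(C)(C)O | intermediate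
4 | 3,4-dihydroxybenzaldehyde | O=Cc1ccc(O)c(O)c1 | starting material
5 | (E)-chalcone (3,4-dihydroxy B ring; 2',4',6'-trihydroxy-3'-hydroxygeranyl A ring) | C/C(=C\Cc1c(O)cc(O)c(C(=O)/C=C/c2ccc(O)c(O)c2)c1O)CCCC(C)(C)O | intermediate
6 | Prokinawan, (2S)-flavanone | C/C(=C\Cc1c(O)cc2c(c1O)C(=O)C[C@@H](c1ccc(O)c(O)c1)O2)CCCC(C)(C)O | target

**Total step count:** 3. **Longest linear sequence:** 3 steps (1 → 3 → 5 → 6).

## Three steps most likely to fail
1. **Step 3 (ee and regiochemistry).** Enantioselectivity may be low on this polyphenolic substrate, or the 8-substituted isomer may form. Fallback: cyclize with recombinant chalcone isomerase in pH 7 buffer, which is (S)-selective for 6'-hydroxychalcones. Alternatively, cyclize racemically with mild base and resolve by preparative chiral HPLC, which also removes the 8-isomer.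
2. **Step 1 (Pd–H hydroarylation).** O-allylation, dialkylation or poor E/Z selectivity are possible. Fallback: Mukaiyama hydration (Co(acac)2, PhSiH3, O2) of geranyl acetate to 7-hydroxygeranyl acetate, then linear-selective Pd Tsuji–Trost C-allylation of **1**.
3. **Step 2 (unprotected catechol aldehyde).** Low yield from aldehyde deactivation or catechol oxidation is possible. Fallback: use the 3,4-diallyloxybenzaldehyde, condense, and remove the allyl groups with Pd(PPh3)4/morpholine before the cyclization, which is compatible with the acid-sensitive chain.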